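## Structural features

The target has a single carbocycle, the cyclohexane ring of quinic acid, in which C1 carries a carboxylic acid and a tertiary oxygen esterified by (E)-3,4-dihydroxycinnamic (caffeic) acid, C3, C4 and C5 carry contiguous secondary hydroxyls, and C2 and C6 are methylenes. C3 and C5 are both R; the C4 hydroxyl is cis to the C3 hydroxyl and to the C1 acyloxy oxygen and trans to the C5 hydroxyl, which shares its face with the carboxyl group. C1 and C4 are stereogenic only through their mutual cis/trans relationship. With C4 as a carbonyl, only the like-configured centres C3 and C5 remain, related by a local twofold axis through C1 and C4, and C1 is no longer a stereocentre. Fragile groups are the hindered tertiary ester (acyl migration or hydrolysis under base), the cinnamate double bond (hydrogenation, conjugate addition), the catechol (oxidation) and the hydroxy acid (1,5-lactonisation under forcing acid). The real difficulties are placing the caffeoyl group on the most hindered oxygen and setting the trans-disposed C3 and C5 oxygens absolutely without a chiral-pool cyclitol. The plan exploits the C4 ketone flanked by the methylenes C3 and C5 in a ring whose C1 is already fully substituted: this ketone is achiral and can be oxygenated at both α-carbons through its enamine under catalyst control.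

## Logic of the disconnections

**16 ⇒ 15.** The O–C bonds of the tert-butyl ester and of the two aryl methoxymethyl acetals are cut. All three are acid-labile, so one operation unmasks the acid and the catechol at the very end, after every oxidising, reducing and basic step. The forward step must be an acidolysis that neither moves the acyl group from O1 nor closes the 1,5-lactone.

**15 ⇒ 14.** The C3 and C5 hydroxyls are traced back to O–N bonds of two anilinooxy ethers, because that is the form in which the oxygens are installed. Nothing is simplified structurally. The forward step must cleave N–O reductively without touching the cinnamate double bond, the acetals or the esters.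

**14 ⇒ 13.** The C4–H bond is cut (carbinol to ketone). This removes C4 as a stereocentre and, with it, the stereogenicity of C1, leaving only C3 and C5. The forward step must deliver hydride to the face that puts the new hydroxyl cis to the C1 acyloxy group, and only the ring conformation can direct this.

**13 ⇒ 9 + 10 (twice).** The C3–O and C5–O bonds are cut. All stereocentres disappear and 9 is achiral. The forward step must form both bonds with the same absolute sense under catalyst control, attack through oxygen of 10 and not nitrogen, and functionalise both α-carbons, which consumes two molecules of 10. The mono-adducts 11 and 12 are allowed to form as a mixture because they converge.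

**9 ⇒ 6 + 7 (through 8).** The ring bonds C1–C6 and C2–C3 are cut as a [4+2] retron, the C4 carbonyl being the hydrolysed silyl enol ether of 8. The ring, the quaternary carbon and the finished tertiary caffeoyl ester then come from two acyclic pieces. The forward step needs 1,4 ("para") regiochemistry and reaction at the acrylate double bond of 6, not at its cinnamate double bond.

**6 ⇒ 3 + 4 (through 5).** The acyl–oxygen bond of the enol ester is cut. The caffeoyl unit is thereby attached while the future tertiary oxygen is still an unhindered enolate oxygen. The forward step needs O- and not C-acylation of the enolate of 4 and a neutral activation of 3, since the aryl acetals do not tolerate hydrogen chloride.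

**3 ⇒ 1 (through 2).** The two phenolic O–CH2 bonds are cut. The catechol must be masked against acyl chloride formation, the nitroso oxidant and hydride. The forward step must hydrolyse the acyl acetal of 2 and leave the two aryl acetals.

## Other disconnections considered

Alternative 1: The C1–C6 ring bond is cut and the carbocycle is traced to the six-membered vinyl lactone A2, whose carbonyl carbon is the future carboxyl and whose ring oxygen sits on the future C4. In the forward sense LiN(i-Pr)2 and Me3SiCl would O-silylate the enolate of A2, and the [3,3] shift that follows, necessarily through a boat, forms C1–C6, breaks C4–O and delivers the cyclohexene acid A1. The cis relationship of silyloxy and vinyl groups in A2 becomes the cis relationship of O1 and the C3 silyloxy group.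

- In its favour: the quaternary C1 is created as a true stereocentre by a concerted, stereospecific transfer of chirality. On stereochemical security this plan is the better one, because the chosen route leaves the C1/C4 relationship to a hydride reduction under conformational control. As a ring-forming event the rearrangement is the equal of the cycloaddition used in the chosen route.
- Against it: A2 already contains two stereocentres that need their own asymmetric synthesis. The C4=C5 alkene of A1 must become a trans-diol (O4 syn, O5 anti to O3), which needs a hydroxyl-directed epoxidation and an opening at C5, not a one-step dihydroxylation. The caffeoyl group can only be attached after the 4-methoxybenzyl ether is removed, that is, by acylating the hindered tertiary alcohol, which the chosen plan avoids.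
- Comparison: structurally it builds C1 more securely but leaves C4 and C5 to later substrate control. Mechanistically a pericyclic chirality transfer stands against two catalyst-controlled enamine oxygenations. On step economy it is estimated to be about twice as long as the chosen plan.

Alternative 2: The same two ring bonds as in the chosen route (C1–C6 and C2–C3) are cut, but the cycloaddition itself is made enantioselective. The diene A5 and the acyloxyacrolein A4, activated as its iminium ion by a chiral primary ammonium salt, would combine to A3 with C1 set. Oxidation of the formyl group to the carboxyl would then allow O5 to be placed by iodolactonisation, and after dehydroiodination the rigid bicyclic framework would direct a syn-dihydroxylation that brings in O3 and O4.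

- In its favour: the phosphonoacetate on O1 is a latent caffeate, to be completed by a Horner–Wadsworth–Emmons olefination, so no tertiary alcohol is acylated; on this point the two plans are equal. The [4+2] logic is the same and equally reliable. The relay through a rigid bicycle is a more secure way to the C4 configuration than the reduction of 13, a point on which this alternative is better.
- Against it: A5 is a gaseous diene without the donor substituent that makes 7 reactive and regioselective, and face discrimination with so small a diene is less assured. Its key step sets one stereocentre where the chosen one sets two. The dihydroxylation must precede the olefination to avoid the cinnamate alkene. A lactone must finally be opened next to a base-sensitive tertiary caffeate.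
- Comparison: structurally it fixes C1 first and relays the rest, where the chosen plan fixes C3 and C5 first and relays C4. Mechanistically iminium catalysis of a cycloaddition stands against enamine catalysis of a heteroatom transfer. On step economy about ten steps are estimated against seven.

Alternative 3: The C1–C2 bond is cut and the carbocycle is traced to the pyranoid heptulosonate A7, which carries an exocyclic enol ether. Hg(OCOCF3)2 (divalent mercury) in aqueous acetone would hydrate that enol ether. Ring opening then unmasks the C3 carbonyl and the C1 keto ester, and the mercury-bearing C2 closes onto C1 in an aldol step to give A6.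

- In its favour: C4 and C5 come from a sugar with defined absolute configuration, which is the equal of catalyst control and does not depend on an enantioselective step. The ring and the tertiary carbinol form in one biomimetic operation. The later reduction of the C3 ketone, with the axial C1 oxygen shielding one face, should be at least as predictable as the reduction of 13.
- Against it: A7 needs a long carbohydrate sequence. A toxic mercury salt is used. The C1 configuration depends on substrate control in the aldol step. A6 is a β-hydroxy ketone prone to dehydration. Benzyl ethers cannot be hydrogenolysed once the cinnamate is present. The caffeoyl group again has to be placed on the free tertiary hydroxyl, which the chosen plan avoids.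
- Comparison: structurally the stereocentres are inherited instead of made. Mechanistically an organomercury aldol closure replaces a cycloaddition. On step economy it is clearly the longest of the four plans.

Key step: step 4

Remark: 4 and 7 are treated as purchased materials. Every compound containing C1 before step 4 is achiral or racemic, which has no consequence because C1 is not a stereocentre in 9 or 13.

Remark: at each α-carbon of 13 the CIP order is O > C4 > CH2 > H, as in 2-(anilinooxy)cyclohexanone, so the R,R isomer that maps onto C3 and C5 of 16 is the one expected from L-proline.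

## Route

Step 1
Reactants: 1 caffeic acid
Product: 3 (E)-3-[3,4-bis(methoxymethoxy)phenyl]prop-2-enoic acid, via tris(methoxymethyl) derivative 2 (not isolated)
Conditions: MOMCl (3.5 equiv), i-Pr2NEt (4.5 equiv), DMF/CH2Cl2, 0 °C → rt; then LiOH (3 equiv), THF/MeOH/H2O, rt; cold 1 M HCl to pH 4
Reagents that add atoms: chloromethyl methyl ether, COCCl; lithium hydroxide, [Li+].[OH-] (one carboxyl oxygen of 3)
Why: O-alkylation of the two phenoxides and the carboxylate by the chloromethyl ether caps all three oxygens as acetals; the acyl acetal is far more electrophilic than the aryl acetals and is saponified selectively by hydroxide, the E double bond being untouched.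

Step 2
Reactants: 3 (E)-3-[3,4-bis(methoxymethoxy)phenyl]prop-2-enoic acid; 4 tert-butyl pyruvate
Product: 6 tert-butyl 2-{[(E)-3-(3,4-bis(methoxymethoxy)phenyl)prop-2-enoyl]oxy}prop-2-enoate, via acyl chloride 5 (not isolated)
Conditions: Me2C=C(Cl)NMe2 (1.1 equiv), CH2Cl2, 0 °C → rt; then 4 (1.5 equiv), Et3N (2.5 equiv), 4-(dimethylamino)pyridine (10 mol %), CH2Cl2, −20 → 0 °C
Reagents that add atoms: 1-chloro-N,N,2-trimethylprop-1-en-1-amine, CC(C)=C(Cl)N(C)C (supplies only the chlorine of 5; no atom of it remains in 6)
Why: The α-chloroenamine converts the acid into the acyl chloride without free hydrogen chloride, so the aryl acetals survive; triethylamine enolises the α-keto ester and the enolate oxygen is acylated (enol ester formation), giving the 2-acyloxyacrylate with the caffeoyl group already on the future tertiary oxygen.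

Step 3
Reactants: 6 tert-butyl 2-{[(E)-3-(3,4-bis(methoxymethoxy)phenyl)prop-2-enoyl]oxy}prop-2-enoate; 7 2-(trimethylsilyloxy)buta-1,3-diene
Product: 9 tert-butyl 1-{[(E)-3-(3,4-bis(methoxymethoxy)phenyl)prop-2-enoyl]oxy}-4-oxocyclohexane-1-carboxylate, via silyl enol ether 8 (not isolated)
Conditions: 7 (3 equiv), 2,6-di-tert-butyl-4-methylphenol (trace, radical inhibitor), PhMe, 110 °C, sealed tube; then 1 M HCl/THF, 0 °C, 15 min
Reagents that add atoms: none
Why: Thermal normal-demand Diels–Alder reaction in which the donor on C2 of the diene makes its C1 the nucleophilic terminus, which bonds to the acrylate CH2, so the silyloxy carbon ends 1,4 to the quaternary carbon; the 1,2-disubstituted, aryl-conjugated cinnamate double bond is a much poorer dienophile. Brief cold aqueous acid hydrolyses the silyl enol ether to the achiral ketone and spares the aryl acetals and the tert-butyl ester.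

Step 4
Reactants: 9 tert-butyl 1-{[(E)-3-(3,4-bis(methoxymethoxy)phenyl)prop-2-enoyl]oxy}-4-oxocyclohexane-1-carboxylate; 10 nitrosobenzene
Product: 13 tert-butyl (3R,5R)-3,5-bis(anilinooxy)-1-{[(E)-3-(3,4-bis(methoxymethoxy)phenyl)prop-2-enoyl]oxy}-4-oxocyclohexane-1-carboxylate, via (1S,3R)-mono(anilinooxy) ketone 11 (not isolated), via (1R,3R)-mono(anilinooxy) ketone 12 (not isolated)
Conditions: L-proline (30 mol %), 10 (3 equiv in all, added over 12 h by syringe pump), DMF, 0 °C
Reagents that add atoms: nitrosobenzene (the second molecule of 10 that is taken up), O=Nc1ccccc1
Why: L-Proline condenses with the C4 carbonyl of 9 to an enamine towards C3 or C5, its carboxylic acid hydrogen-bonds to the nitrogen of 10, and the enamine carbon attacks the nitroso oxygen in that organised anti-enamine transition state; hydrolysis releases the mono-adducts 11 and 12 and the catalyst. A second catalytic cycle, in which the enamine forms preferentially towards the remaining methylene, takes up a second molecule of 10 at the other α-carbon and gives 13. The closest known reaction type is the proline-catalysed α-aminoxylation of cyclohexanones with nitrosobenzene, including the α,α′-double aminoxylation of 4,4-disubstituted cyclohexanones. No ring is closed; two C–O bonds are formed. Both new stereocentres (C3 and C5) are set by the catalyst: by the hydrogen-bonded model L-proline delivers oxygen to the enamine face that gives R, as it does with cyclohexanone itself, and the C1 substituents, three bonds from the reacting carbon, should not override it. Because C1 is not a stereocentre in 13, 11 and 12 converge on one product, and a facial error in either cycle ends in an achiral, separable cis-3,5 isomer and not in the enantiomer, so the enantiomeric purity of 13 should exceed that of a single aminoxylation. The step needs O- over N-attack (secured by the acid function of proline), enamine formation at the unsubstituted α-carbon in the second cycle (secured by substitution, which also protects the first centre from epimerisation) and inertness of the rest of the molecule (the cinnamate ester cannot form an enamine and the capped catechol cannot be oxidised); slow addition of 10 limits its self-condensation.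

Step 5
Reactants: 13 tert-butyl (3R,5R)-3,5-bis(anilinooxy)-1-{[(E)-3-(3,4-bis(methoxymethoxy)phenyl)prop-2-enoyl]oxy}-4-oxocyclohexane-1-carboxylate
Product: 14 tert-butyl (3R,5R)-3,5-bis(anilinooxy)-1-{[(E)-3-(3,4-bis(methoxymethoxy)phenyl)prop-2-enoyl]oxy}-4-hydroxycyclohexane-1-carboxylate (4-hydroxyl cis to the 1-acyloxy group)
Conditions: NaBH4 (1.5 equiv), THF/MeOH (4:1), −78 → −40 °C; sat. aq. NH4Cl
Reagents that add atoms: none
Why: Hydride addition to a cyclohexanone: in the preferred chair (ester equatorial; the C1 acyloxy group and the anilinooxy group syn to it axial; the other anilinooxy group equatorial) the small hydride should attack C4 axially, anti to the axial α-C–O bond (Felkin–Anh-type polar control, only axial hydrogens on that face), giving the equatorial alcohol cis to the C1 acyloxy group. The low temperature spares both esters and avoids base-induced loss of aniline from the α-aminoxy ketone.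

Step 6
Reactants: 14 tert-butyl (3R,5R)-3,5-bis(anilinooxy)-1-{[(E)-3-(3,4-bis(methoxymethoxy)phenyl)prop-2-enoyl]oxy}-4-hydroxycyclohexane-1-carboxylate
Product: 15 tert-butyl (3R,5R)-1-{[(E)-3-(3,4-bis(methoxymethoxy)phenyl)prop-2-enoyl]oxy}-3,4,5-trihydroxycyclohexane-1-carboxylate (4-hydroxyl cis to the 1-acyloxy group)
Conditions: Zn dust (excess), AcOH/THF/H2O (3:1:1), rt
Reagents that add atoms: none
Why: Dissolving-metal reductive cleavage of the two weak N–O bonds frees the C3 and C5 hydroxyls and aniline without touching the C–O stereocentres, the cinnamate double bond, the acetals or the tert-butyl ester; the mildly acidic, non-hydrogenating medium also gives acyl migration from O1 no opportunity.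

Step 7
Reactants: 15 tert-butyl (3R,5R)-1-{[(E)-3-(3,4-bis(methoxymethoxy)phenyl)prop-2-enoyl]oxy}-3,4,5-trihydroxycyclohexane-1-carboxylate
Product: 16 1-O-caffeoylquinic acid
Conditions: CF3CO2H/CH2Cl2/H2O (10:10:1), 0 °C → rt; evaporation below 25 °C, reversed-phase chromatography
Reagents that add atoms: none
Why: Acidolysis cleaves the tert-butyl ester by alkyl–oxygen fission (loss of 2-methylpropene) and the aryl acetals by oxocarbenium hydrolysis, with water as the cation trap. The tertiary C1–O bond does not ionise next to the carboxyl group and, with no base present, the caffeoyl group should stay on O1; no stereocentre is involved.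

## Compound list

1 | caffeic acid, (E)-3-(3,4-dihydroxyphenyl)prop-2-enoic acid | O=C(O)/C=C/c1ccc(O)c(O)c1 | starting material
2 | methoxymethyl (E)-3-[3,4-bis(methoxymethoxy)phenyl]prop-2-enoate (formed in the flask, not isolated) | COCOC(=O)/C=C/c1ccc(OCOC)c(OCOC)c1 | intermediate
3 | (E)-3-[3,4-bis(methoxymethoxy)phenyl]prop-2-enoic acid | COCOc1ccc(/C=C/C(=O)O)cc1OCOC | intermediate
4 | tert-butyl pyruvate (tert-butyl 2-oxopropanoate) | CC(=O)C(=O)OC(C)(C)C | starting material
5 | (E)-3-[3,4-bis(methoxymethoxy)phenyl]prop-2-enoyl chloride (formed in the flask, not isolated) | COCOc1ccc(/C=C/C(=O)Cl)cc1OCOC | intermediate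
6 | tert-butyl 2-{[(E)-3-(3,4-bis(methoxymethoxy)phenyl)prop-2-enoyl]oxy}prop-2-enoate | C=C(OC(=O)/C=C/c1ccc(OCOC)c(OCOC)c1)C(=O)OC(C)(C)C | intermediate
7 | 2-(trimethylsilyloxy)buta-1,3-diene | C=CC(=C)O[Si](C)(C)C | starting material
8 | tert-butyl 1-{[(E)-3-(3,4-bis(methoxymethoxy)phenyl)prop-2-enoyl]oxy}-4-(trimethylsilyloxy)cyclohex-3-ene-1-carboxylate (racemic; formed in the flask, not isolated) | COCOc1ccc(/C=C/C(=O)OC2(C(=O)OC(C)(C)C)CC=C(O[Si](C)(C)C)CC2)cc1OCOC | intermediate
9 | tert-butyl 1-{[(E)-3-(3,4-bis(methoxymethoxy)phenyl)prop-2-enoyl]oxy}-4-oxocyclohexane-1-carboxylate (achiral) | COCOc1ccc(/C=C/C(=O)OC2(C(=O)OC(C)(C)C)CCC(=O)CC2)cc1OCOC | intermediate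
10 | nitrosobenzene | O=Nc1ccccc1 | starting material
11 | tert-butyl (1S,3R)-3-(anilinooxy)-1-{[(E)-3-(3,4-bis(methoxymethoxy)phenyl)prop-2-enoyl]oxy}-4-oxocyclohexane-1-carboxylate (anilinooxy cis to the ester group; formed in the flask, not isolated) | COCOc1ccc(/C=C/C(=O)O[C@]2(C(=O)OC(C)(C)C)C[C@@H](ONc3ccccc3)C(=O)CC2)cc1OCOC | intermediate
12 | tert-butyl (1R,3R)-3-(anilinooxy)-1-{[(E)-3-(3,4-bis(methoxymethoxy)phenyl)prop-2-enoyl]oxy}-4-oxocyclohexane-1-carboxylate (anilinooxy cis to the acyloxy group; formed in the flask, not isolated) | COCOc1ccc(/C=C/C(=O)O[C@]2(C(=O)OC(C)(C)C)CCC(=O)[C@H](ONc3ccccc3)C2)cc1OCOC | intermediate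
13 | tert-butyl (3R,5R)-3,5-bis(anilinooxy)-1-{[(E)-3-(3,4-bis(methoxymethoxy)phenyl)prop-2-enoyl]oxy}-4-oxocyclohexane-1-carboxylate | COCOc1ccc(/C=C/C(=O)OC2(C(=O)OC(C)(C)C)C[C@@H](ONc3ccccc3)C(=O)[C@H](ONc3ccccc3)C2)cc1OCOC | intermediate
14 | tert-butyl (3R,5R)-3,5-bis(anilinooxy)-1-{[(E)-3-(3,4-bis(methoxymethoxy)phenyl)prop-2-enoyl]oxy}-4-hydroxycyclohexane-1-carboxylate, 4-hydroxyl cis to the 1-acyloxy group | COCOc1ccc(/C=C/C(=O)O[C@]2(C(=O)OC(C)(C)C)C[C@@H](ONc3ccccc3)[C@H](O)[C@H](ONc3ccccc3)C2)cc1OCOC | intermediate
15 | tert-butyl (3R,5R)-1-{[(E)-3-(3,4-bis(methoxymethoxy)phenyl)prop-2-enoyl]oxy}-3,4,5-trihydroxycyclohexane-1-carboxylate, 4-hydroxyl cis to the 1-acyloxy group (tert-butyl ester of the bis-MOM-protected target) | COCOc1ccc(/C=C/C(=O)O[C@]2(C(=O)OC(C)(C)C)C[C@@H](O)[C@H](O)[C@H](O)C2)cc1OCOC | intermediate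
16 | 1-O-caffeoylquinic acid: (3R,5R)-1-{[(E)-3-(3,4-dihydroxyphenyl)prop-2-enoyl]oxy}-3,4,5-trihydroxycyclohexane-1-carboxylic acid; the 4-hydroxyl is cis to the 1-acyloxy group, the flanking hydroxyl cis to it is also cis to the acyloxy group, the other flanking hydroxyl is cis to the carboxyl | O=C(/C=C/c1ccc(O)c(O)c1)O[C@]1(C(=O)O)C[C@@H](O)[C@H](O)[C@H](O)C1 | target

## Step count and least certain steps

Total step count: 7. Longest linear sequence: 7 steps (1 → 16); 4, 7 and 10 enter as purchased materials.

**Step 4 (key step).** The most likely failure is stalling after the first aminoxylation, because the second enamine must form on a ketone that already carries an inductively withdrawing α-substituent, while 10 is consumed by self-condensation. A second risk is loss of aniline from 13 by N–O fragmentation on work-up or on silica. The fallback sets out from 9 and comes back at 15, and replaces aminocatalysis by two reagent-controlled enolate hydroxylations. Compound 9 would be deprotonated with NaN(SiMe3)2 in THF at −78 °C (only the ketone α-hydrogens are acidic) and the enolate oxidised with the antipode of (camphorsulfonyl)oxaziridine that delivers the 3R alcohol, giving tert-butyl (3R)-1-{[(E)-3-(3,4-bis(methoxymethoxy)phenyl)prop-2-enoyl]oxy}-3-hydroxy-4-oxocyclohexane-1-carboxylate F1 as both C1 epimers. Et3SiCl and imidazole would then give the triethylsilyl ether F2. A second kinetic enolisation, now towards the unsubstituted α-carbon, and the same oxidant would give the (3R,5R)-3-hydroxy-5-(triethylsilyloxy) ketone F3. HF·pyridine would give the (3R,5R)-3,5-dihydroxy-4-oxo compound F4, in which C1 is again not a stereocentre, and NaBH4 at −78 °C, with the facial argument of step 5, would lead to 15. The enantioselectivity of this oxidant is expected to be lower and less predictable than that of aminocatalysis; as in the main route, facial errors are diverted into cis diastereomers.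

**Step 5.** The most likely failure is poor facial selectivity. Hydride should attack anti to whichever α-C–O bond is axial, and the two chairs then give opposite C4 epimers. The preference for the chair with the ester equatorial rests only on the smaller axial demand of the acyloxy group and on a less severe syn-diaxial contact. The fallback sets out from 13 and comes back at 14. The C4 epimer of 14, tert-butyl (3R,5R)-3,5-bis(anilinooxy)-1-{[(E)-3-(3,4-bis(methoxymethoxy)phenyl)prop-2-enoyl]oxy}-4-hydroxycyclohexane-1-carboxylate with the 4-hydroxyl trans to the 1-acyloxy group F5, would be separated by chromatography. A Mitsunobu reaction (chloroacetic acid, PPh3, diisopropyl azodicarboxylate, THF) would invert it to the chloroacetate of 14 F6. Thiourea and NaHCO3 in ethanol would then remove the chloroacetyl group under conditions that leave the tertiary caffeate alone, giving 14.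

**Step 3.** The most likely failure is polymerisation of the captodative acrylate or thermal decomposition of the diene before the cycloaddition is complete. Competing cycloaddition at the cinnamate is less likely. The fallback sets out from 5 and comes back at 9. It gives up the advantage of never acylating a tertiary alcohol, but uses only standard operations. Purchased tert-butyl 4-oxocyclohexane-1-carboxylate F7 would be ketalised with 1,2-bis(trimethylsilyloxy)ethane and a trace of Me3SiOTf to tert-butyl 1,4-dioxaspiro[4.5]decane-8-carboxylate F8. Its ester enolate (LiN(i-Pr)2, THF, −78 °C) would be hydroxylated with 3-phenyl-2-(phenylsulfonyl)oxaziridine to tert-butyl 8-hydroxy-1,4-dioxaspiro[4.5]decane-8-carboxylate F9. The lithium alkoxide of F9 (LiN(SiMe3)2) would be acylated with 5 to tert-butyl 8-{[(E)-3-(3,4-bis(methoxymethoxy)phenyl)prop-2-enoyl]oxy}-1,4-dioxaspiro[4.5]decane-8-carboxylate F10. Pyridinium p-toluenesulfonate in wet acetone would remove the dioxolane and give 9.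

**Step 7.** The most likely failure is electrophilic capture of the released methoxymethyl and tert-butyl cations (or of formaldehyde) by the catechol ring or the cis-3,4-diol, or acid-promoted 1,5-lactonisation during concentration. The fallback sets out from 15 and comes back at 16, and separates the two unmasking events. ZnBr2 and 1-propanethiol in CH2Cl2 at 0 °C would remove the two methoxymethyl groups, their CH2 carbons being trapped as a dithioacetal, and give tert-butyl 1-O-caffeoylquinate F11. CF3CO2H/CH2Cl2 with triisopropylsilane as cation trap at 0 °C would then cleave the tert-butyl ester, with no formaldehyde source present, and give 16.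

## Further compounds

F1 | step 4 | tert-butyl (3R)-1-{[(E)-3-(3,4-bis(methoxymethoxy)phenyl)prop-2-enoyl]oxy}-3-hydroxy-4-oxocyclohexane-1-carboxylate (both C1 epimers) | COCOc1ccc(/C=C/C(=O)OC2(C(=O)OC(C)(C)C)C[C@@H](O)C(=O)CC2)cc1OCOC
F2 | step 4 | tert-butyl (3R)-1-{[(E)-3-(3,4-bis(methoxymethoxy)phenyl)prop-2-enoyl]oxy}-4-oxo-3-(triethylsilyloxy)cyclohexane-1-carboxylate (both C1 epimers) | COCOc1ccc(/C=C/C(=O)OC2(C(=O)OC(C)(C)C)C[C@@H](O[Si](CC)(CC)CC)C(=O)CC2)cc1OCOC
F3 | step 4 | tert-butyl (3R,5R)-1-{[(E)-3-(3,4-bis(methoxymethoxy)phenyl)prop-2-enoyl]oxy}-3-hydroxy-4-oxo-5-(triethylsilyloxy)cyclohexane-1-carboxylate (both C1 epimers) | COCOc1ccc(/C=C/C(=O)OC2(C(=O)OC(C)(C)C)C[C@@H](O[Si](CC)(CC)CC)C(=O)[C@H](O)C2)cc1OCOC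
F4 | step 4 | tert-butyl (3R,5R)-1-{[(E)-3-(3,4-bis(methoxymethoxy)phenyl)prop-2-enoyl]oxy}-3,5-dihydroxy-4-oxocyclohexane-1-carboxylate | COCOc1ccc(/C=C/C(=O)OC2(C(=O)OC(C)(C)C)C[C@@H](O)C(=O)[C@H](O)C2)cc1OCOC
F5 | step 5 | tert-butyl (3R,5R)-3,5-bis(anilinooxy)-1-{[(E)-3-(3,4-bis(methoxymethoxy)phenyl)prop-2-enoyl]oxy}-4-hydroxycyclohexane-1-carboxylate, 4-hydroxyl trans to the 1-acyloxy group (C4 epimer of 14) | COCOc1ccc(/C=C/C(=O)O[C@]2(C(=O)OC(C)(C)C)C[C@@H](ONc3ccccc3)[C@@H](O)[C@H](ONc3ccccc3)C2)cc1OCOC
F6 | step 5 | tert-butyl (3R,5R)-3,5-bis(anilinooxy)-1-{[(E)-3-(3,4-bis(methoxymethoxy)phenyl)prop-2-enoyl]oxy}-4-(chloroacetoxy)cyclohexane-1-carboxylate, 4-chloroacetoxy cis to the 1-acyloxy group | COCOc1ccc(/C=C/C(=O)O[C@]2(C(=O)OC(C)(C)C)C[C@@H](ONc3ccccc3)[C@H](OC(=O)CCl)[C@H](ONc3ccccc3)C2)cc1OCOC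
F7 | step 3 | tert-butyl 4-oxocyclohexane-1-carboxylate | CC(C)(C)OC(=O)C1CCC(=O)CC1
F8 | step 3 | tert-butyl 1,4-dioxaspiro[4.5]decane-8-carboxylate | CC(C)(C)OC(=O)C1CCC2(CC1)OCCO2
F9 | step 3 | tert-butyl 8-hydroxy-1,4-dioxaspiro[4.5]decane-8-carboxylate | CC(C)(C)OC(=O)C1(O)CCC2(CC1)OCCO2
F10 | step 3 | tert-butyl 8-{[(E)-3-(3,4-bis(methoxymethoxy)phenyl)prop-2-enoyl]oxy}-1,4-dioxaspiro[4.5]decane-8-carboxylate | COCOc1ccc(/C=C/C(=O)OC2(C(=O)OC(C)(C)C)CCC3(CC2)OCCO3)cc1OCOC
F11 | step 7 | tert-butyl 1-O-caffeoylquinate (tert-butyl ester of 16) | O=C(/C=C/c1ccc(O)c(O)c1)O[C@]1(C(=O)OC(C)(C)C)C[C@@H](O)[C@H](O)[C@H](O)C1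
A1 | alternative 1 | (5R)-5-(tert-butyldimethylsilyloxy)-1-(4-methoxybenzyloxy)cyclohex-3-ene-1-carboxylic acid, carboxyl trans to the silyloxy group | COc1ccc(CO[C@]2(C(=O)O)CC=C[C@H](O[Si](C)(C)C(C)(C)C)C2)cc1
A2 | alternative 1 | (5R,6R)-5-(tert-butyldimethylsilyloxy)-6-ethenyl-3-(4-methoxybenzyloxy)oxan-2-one, silyloxy cis to ethenyl, C3 of either configuration | O=C1O[C@H](C=C)[C@H](O[Si](C)(C)C(C)(C)C)CC1OCc1ccc(OC)cc1
A3 | alternative 2 | (S)-1-formylcyclohex-3-en-1-yl (diethoxyphosphoryl)acetate | CCOP(=O)(OCC)CC(=O)O[C@]1(C=O)CC=CCC1
A4 | alternative 2 | 3-oxoprop-1-en-2-yl (diethoxyphosphoryl)acetate (the 2-acyloxyacrolein) | CCOP(=O)(OCC)CC(=O)OC(=C)C=O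
A5 | alternative 2 | buta-1,3-diene | C=CC=C
A6 | alternative 3 | methyl 4,5-di-O-benzyl-3-dehydroquinate | COC(=O)[C@@]1(O)C[C@@H](OCc2ccccc2)[C@H](OCc2ccccc2)C(=O)C1
A7 | alternative 3 | methyl (methyl 4,5-di-O-benzyl-3,7-dideoxy-D-threo-hept-6-en-2-ulopyranosid)onate, either anomer | COC(=O)C1(OC)C[C@@H](OCc2ccccc2)[C@H](OCc2ccccc2)C(=C)O1
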